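Cuts: first the three O-benzyl bonds, then the pyrone bonds C4–C5 and O1–C2, then the aryl–acetyl bond and the bond from the bridge carbon to the malonate carbon (made as C=C).
Enabling feature: in the 2-pyrone ring, C2–C3–C4 is a malonyl unit whose middle carbon C3 already bears the ArCH2 group. O1–C6–C5 is the enol of a methyl ketone carrying the (S)-2-oxypropyl chain.
Arene half, forward: 5-hydroxyvanillin is brominated at C2 and benzylated. Its formyl carbon becomes the bridge by Knoevenagel condensation and conjugate reduction, Br is exchanged for a 1-ethoxyvinyl group (masked acetyl), and the diacid is converted into the dichloride.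
Chain half, forward: ethyl (S)-3-hydroxybutanoate is benzylated, taken to the methyl ketone through the Weinreb amide, and silylated at the kinetic enolate.
Rings: the benzene ring is bought. The only ring made, the pyrone, closes when the two halves are joined, and hydrogenolysis ends the route.
Stereochemistry: the single stereocentre, (S)-CH(OH)CH3, comes from the chiral pool, and none of its bonds is broken later.

Key step: step 12

Assumption: the buffered bromination of 1 is taken to enter C2, as it does with isovanillin. This should be checked on 3, where the remaining aryl H should show an NOE to OMe and CHO. Locants: arene C1 bears the bridge (CHO in 1–3), C2 Br/acetyl, C3 and C4 the oxygens, C5 OMe, C6 H. Pyrone: O1, C2 (C=O), C3 (bridge), C4 (OH), C5 (H), C6 (side chain).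

Step 1
Reactants: 1 5-hydroxyvanillin (3,4-dihydroxy-5-methoxybenzaldehyde)
Product: 2 2-bromo-3,4-dihydroxy-5-methoxybenzaldehyde
Conditions: Br2 (1.0 equiv), NaOAc, AcOH, 15 °C → rt
Reagents that add atoms: bromine BrBr
Why: Electrophilic aromatic bromination in which the free 3-OH directs ortho into C2, a position also para to the 5-OMe group, as in the conversion of isovanillin into 2-bromoisovanillin under the same buffered conditions, while C6 is screened by the in-plane methyl of the 5-OMe group and the formyl group makes the catechol less prone to oxidation.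

Step 2
Reactants: 2 2-bromo-3,4-dihydroxy-5-methoxybenzaldehyde
Product: 3 3,4-bis(benzyloxy)-2-bromo-5-methoxybenzaldehyde
Conditions: BnBr (2.4 equiv), K2CO3, DMF, 50 °C
Reagents that add atoms: benzyl bromide BrCc1ccccc1
Why: Williamson ether synthesis on both phenoxides gives ethers that withstand base, Pd(0), HCl and acyl chlorides and can be removed together in the last step.

Step 3
Reactants: 3 3,4-bis(benzyloxy)-2-bromo-5-methoxybenzaldehyde; 4 dimethyl malonate
Product: 5 dimethyl 2-{[3,4-bis(benzyloxy)-2-bromo-5-methoxyphenyl]methylidene}propanedioate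
Conditions: piperidine (cat.), AcOH (cat.), toluene, reflux, Dean–Stark
Reagents that add atoms: none
Why: Knoevenagel condensation under piperidinium acetate catalysis with azeotropic removal of water is routine for ortho-halogenated alkoxybenzaldehydes and turns the formyl carbon into the future bridge carbon.

Step 4
Reactants: 5 dimethyl 2-{[3,4-bis(benzyloxy)-2-bromo-5-methoxyphenyl]methylidene}propanedioate
Product: 6 dimethyl 2-{[3,4-bis(benzyloxy)-2-bromo-5-methoxyphenyl]methyl}propanedioate
Conditions: NaBH4, THF/MeOH, 0 °C
Reagents that add atoms: none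
Why: Conjugate hydride reduction of an arylidene malonate by NaBH4 leaves the aryl bromide, the benzyl ethers and (at 0 °C) the esters untouched, which catalytic hydrogenation would not.

Step 5
Reactants: 6 dimethyl 2-{[3,4-bis(benzyloxy)-2-bromo-5-methoxyphenyl]methyl}propanedioate
Product: 7 dimethyl 2-{[3,4-bis(benzyloxy)-2-(1-ethoxyethenyl)-5-methoxyphenyl]methyl}propanedioate
Conditions: Bu3SnC(OEt)=CH2, PdCl2(PPh3)2 (5 mol %), toluene, 100 °C; filtration through Et3N-deactivated silica
Reagents that add atoms: tributyl(1-ethoxyvinyl)stannane CCCC[Sn](CCCC)(CCCC)C(=C)OCC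
Why: Stille coupling of the aryl bromide with an acetyl-anion equivalent runs under neutral conditions that do not deprotonate the malonate, and the enol ether is kept on purpose so that no ketone is present in the basic step that follows.

Step 6
Reactants: 7 dimethyl 2-{[3,4-bis(benzyloxy)-2-(1-ethoxyethenyl)-5-methoxyphenyl]methyl}propanedioate
Product: 9 2-{[2-acetyl-3,4-bis(benzyloxy)-5-methoxyphenyl]methyl}propanedioic acid, via dipotassium enol-ether malonate 8 (not isolated)
Conditions: KOH, THF/MeOH/H2O, rt → 40 °C; Et2O wash; then 2 M HCl, THF, 0 °C → rt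
Reagents that add atoms: potassium hydroxide [K+].[OH-]; water O
Why: Saponification while the ketone is still masked excludes the 5-exo-trig aldol addition of the malonate anion to an ortho-acetyl group, the ether wash removes tin residues, and the acidification hydrolyses the enol ether and protonates both carboxylates at a temperature at which a malonic acid does not decarboxylate.

Step 7
Reactants: 9 2-{[2-acetyl-3,4-bis(benzyloxy)-5-methoxyphenyl]methyl}propanedioic acid
Product: 10 2-{[2-acetyl-3,4-bis(benzyloxy)-5-methoxyphenyl]methyl}propanedioyl dichloride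
Conditions: (COCl)2 (3 equiv), DMF (cat.), CH2Cl2, 0 °C → rt; evaporation, used crude
Reagents that add atoms: oxalyl chloride O=C(Cl)C(=O)Cl
Why: Acid chloride formation through the catalytic Vilsmeier-type chloroiminium salt proceeds at or below room temperature without decarboxylation, and without a Lewis acid neither the hindered aryl ketone nor the free arene position C6 should react with the acyl chlorides.

Step 8
Reactants: 11 ethyl (S)-3-hydroxybutanoate
Product: 12 ethyl (S)-3-(benzyloxy)butanoate
Conditions: BnOC(=NH)CCl3, TfOH (cat.), CH2Cl2/cyclohexane, 0 °C → rt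
Reagents that add atoms: benzyl 2,2,2-trichloroacetimidate N=C(OCc1ccccc1)C(Cl)(Cl)Cl
Why: Acid-catalysed trichloroacetimidate benzylation avoids the alkoxide that would invite retro-aldol or E1cB pathways and does not break the C–O bond of the stereocentre, so the (S) configuration is retained.

Step 9
Reactants: 12 ethyl (S)-3-(benzyloxy)butanoate
Product: 13 (S)-3-(benzyloxy)-N-methoxy-N-methylbutanamide
Conditions: MeNH(OMe)·HCl, i-PrMgCl, THF, −20 °C → 0 °C
Reagents that add atoms: N,O-dimethylhydroxylamine hydrochloride CNOC.Cl
Why: Weinreb amide formation by direct aminolysis of the ester with the chloromagnesium amide is fast at −20 °C, where the β-benzyloxy group is not eliminated.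

Step 10
Reactants: 13 (S)-3-(benzyloxy)-N-methoxy-N-methylbutanamide
Product: 14 (S)-4-(benzyloxy)pentan-2-one
Conditions: MeMgBr, THF, 0 °C; aq NH4Cl
Reagents that add atoms: methylmagnesium bromide C[Mg]Br
Why: In the Weinreb ketone synthesis the chelated tetrahedral adduct persists until the quench, so only one methyl group is delivered, and the stereocentre, β to the carbonyl group, is not involved.

Step 11
Reactants: 14 (S)-4-(benzyloxy)pentan-2-one
Product: 16 {[(4S)-4-(benzyloxy)pent-1-en-2-yl]oxy}trimethylsilane, via kinetic lithium enolate 15 (not isolated)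
Conditions: 14 added to LDA, THF, −78 °C; TMSCl, −78 °C → 0 °C; pentane, cold aq NaHCO3; used without chromatography
Reagents that add atoms: chlorotrimethylsilane C[Si](C)(C)Cl; lithium diisopropylamide [Li+].CC(C)[N-]C(C)C (lithium appears in 15 only)
Why: Kinetic deprotonation by the hindered amide base at −78 °C removes a methyl proton rather than the more crowded C3–H, whose loss would open an E1cB path, and O-silylation of the enolate fixes the terminal C=C bond.

Step 12
Reactants: 10 2-{[2-acetyl-3,4-bis(benzyloxy)-5-methoxyphenyl]methyl}propanedioyl dichloride; 16 {[(4S)-4-(benzyloxy)pent-1-en-2-yl]oxy}trimethylsilane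
Product: 18 3-{[2-acetyl-3,4-bis(benzyloxy)-5-methoxyphenyl]methyl}-6-[(2S)-2-(benzyloxy)propyl]-4-hydroxy-2H-pyran-2-one, via 3,5-dioxoacyl chloride 17 (not isolated)
Conditions: 16 (1.3 equiv), CH2Cl2/Et2O, −78 °C → rt, no base, no Lewis acid
Reagents that add atoms: none
Why: This is an Effenberger-type [3+3] pyrone annulation, the known reaction of monosubstituted malonyl dichlorides with ketone trimethylsilyl enol ethers in the absence of base or Lewis acid. The nucleophilic CH2 terminus of 16 adds to one COCl group of 10 (or to the chlorocarbonyl ketene that 10 can form by HCl loss), chloride takes the silyl group away as TMSCl, and the C4–C5 bond of 17 is in place. The enol oxygen at C6 of 17 then attacks the second COCl group in a 6-exo-trig O-acylation that makes O1–C2 and closes the only new ring, and enolisation at C4 gives the aromatic 4-hydroxy-2-pyrone, which makes the sequence irreversible. No stereocentre is created, because the epimerisable C3 centre of 17 becomes sp2 and the (S)-carbinol carbon, a benzyl ether β to the enol carbon, takes no part. The regiochemistry needed (H at C5, side chain at C6) is fixed by the terminal C=C bond of 16 and is preserved by mixing at −78 °C, since the first acylation liberates only TMSCl and HCl appears only on ring closure. The chemoselectivity needed is secured because the aryl methyl ketone is unsilylated, twisted between two ortho substituents and able to reach either COCl group only through a seven-membered ring, and because without a Lewis acid the free arene position C6 is not acylated to an indanone.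

Step 13
Reactants: 18 3-{[2-acetyl-3,4-bis(benzyloxy)-5-methoxyphenyl]methyl}-6-[(2S)-2-(benzyloxy)propyl]-4-hydroxy-2H-pyran-2-one
Product: 19 penicanesin D, 3-[(2-acetyl-3,4-dihydroxy-5-methoxyphenyl)methyl]-4-hydroxy-6-[(2S)-2-hydroxypropyl]-2H-pyran-2-one
Conditions: H2 (1 atm), 10% Pd/C, EtOAc/MeOH, rt, stopped when 18 and the partly debenzylated species are consumed
Reagents that add atoms: none
Why: Catalytic hydrogenolysis cleaves the two aryl benzyl ethers and the alkyl benzyl ether at 1 atm, whereas the aromatic hydroxypyrone and the hindered, electron-rich and finally hydrogen-bonded aryl ketone should be reduced far more slowly, and the stereocentre keeps its C–O bond.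

Compound list
1 | 5-hydroxyvanillin (3,4-dihydroxy-5-methoxybenzaldehyde) | COc1cc(C=O)cc(O)c1O | starting material
2 | 2-bromo-3,4-dihydroxy-5-methoxybenzaldehyde | COc1cc(C=O)c(Br)c(O)c1O | intermediate
3 | 3,4-bis(benzyloxy)-2-bromo-5-methoxybenzaldehyde | COc1cc(C=O)c(Br)c(OCc2ccccc2)c1OCc1ccccc1 | intermediate
4 | dimethyl malonate | COC(=O)CC(=O)OC | starting material
5 | dimethyl 2-{[3,4-bis(benzyloxy)-2-bromo-5-methoxyphenyl]methylidene}propanedioate | COc1cc(C=C(C(=O)OC)C(=O)OC)c(Br)c(OCc2ccccc2)c1OCc1ccccc1 | intermediate
6 | dimethyl 2-{[3,4-bis(benzyloxy)-2-bromo-5-methoxyphenyl]methyl}propanedioate | COc1cc(CC(C(=O)OC)C(=O)OC)c(Br)c(OCc2ccccc2)c1OCc1ccccc1 | intermediate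
7 | dimethyl 2-{[3,4-bis(benzyloxy)-2-(1-ethoxyethenyl)-5-methoxyphenyl]methyl}propanedioate | COc1cc(CC(C(=O)OC)C(=O)OC)c(C(=C)OCC)c(OCc2ccccc2)c1OCc1ccccc1 | intermediate
8 | dipotassium 2-{[3,4-bis(benzyloxy)-2-(1-ethoxyethenyl)-5-methoxyphenyl]methyl}propanedioate (not isolated) | [K+].[K+].COc1cc(CC(C(=O)[O-])C(=O)[O-])c(C(=C)OCC)c(OCc2ccccc2)c1OCc1ccccc1 | intermediate
9 | 2-{[2-acetyl-3,4-bis(benzyloxy)-5-methoxyphenyl]methyl}propanedioic acid | COc1cc(CC(C(=O)O)C(=O)O)c(C(C)=O)c(OCc2ccccc2)c1OCc1ccccc1 | intermediate
10 | 2-{[2-acetyl-3,4-bis(benzyloxy)-5-methoxyphenyl]methyl}propanedioyl dichloride | COc1cc(CC(C(=O)Cl)C(=O)Cl)c(C(C)=O)c(OCc2ccccc2)c1OCc1ccccc1 | intermediate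
11 | ethyl (S)-3-hydroxybutanoate | CCOC(=O)C[C@H](C)O | starting material
12 | ethyl (S)-3-(benzyloxy)butanoate | CCOC(=O)C[C@H](C)OCc1ccccc1 | intermediate
13 | (S)-3-(benzyloxy)-N-methoxy-N-methylbutanamide | CON(C)C(=O)C[C@H](C)OCc1ccccc1 | intermediate
14 | (S)-4-(benzyloxy)pentan-2-one | CC(=O)C[C@H](C)OCc1ccccc1 | intermediate
15 | lithium (4S)-4-(benzyloxy)pent-1-en-2-olate (not isolated) | [Li+].[O-]C(=C)C[C@H](C)OCc1ccccc1 | intermediate
16 | {[(4S)-4-(benzyloxy)pent-1-en-2-yl]oxy}trimethylsilane | C=C(O[Si](C)(C)C)C[C@H](C)OCc1ccccc1 | intermediate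
17 | (7S)-2-{[2-acetyl-3,4-bis(benzyloxy)-5-methoxyphenyl]methyl}-7-(benzyloxy)-3,5-dioxooctanoyl chloride (C2 epimers and enol tautomers, not isolated) | COc1cc(CC(C(=O)Cl)C(=O)CC(=O)C[C@H](C)OCc2ccccc2)c(C(C)=O)c(OCc2ccccc2)c1OCc1ccccc1 | intermediate
18 | 3-{[2-acetyl-3,4-bis(benzyloxy)-5-methoxyphenyl]methyl}-6-[(2S)-2-(benzyloxy)propyl]-4-hydroxy-2H-pyran-2-one | COc1cc(Cc2c(O)cc(C[C@H](C)OCc3ccccc3)oc2=O)c(C(C)=O)c(OCc2ccccc2)c1OCc1ccccc1 | intermediate
19 | penicanesin D | COc1cc(Cc2c(O)cc(C[C@H](C)O)oc2=O)c(C(C)=O)c(O)c1O | target

Total step count: 13. Longest linear sequence: 9 (steps 1–7, 12, 13).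

Steps most likely to fail

Step 12.
- **What may go wrong:** the dichloride may lose HCl and the resulting chlorocarbonyl ketene may self-condense. The HCl set free on ring closure may protodesilylate the enol silane or shift its double bond. O-acylation may compete with C-acylation.
- **Fallback:** it sets out from 16 and 3 and comes back at 18.
  - Enol silane 16 is combined with commercial unsubstituted malonyl dichloride (Et2O, −78 °C → rt), the parent case of the annulation, to give 6-[(2S)-2-(benzyloxy)propyl]-4-hydroxy-2H-pyran-2-one F1.
  - In parallel, bromo aldehyde 3, whose C–Br bond is activated by the ortho formyl group, undergoes Stille coupling with tributyl(1-ethoxyvinyl)stannane. This gives 3,4-bis(benzyloxy)-2-(1-ethoxyethenyl)-5-methoxybenzaldehyde F2.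
  - Dilute HCl converts F2 into 2-acetyl-3,4-bis(benzyloxy)-5-methoxybenzaldehyde F3.
  - F1, F3 and Hantzsch ester with catalytic L-proline (CH2Cl2, rt) then undergo a three-component reductive alkylation. Knoevenagel condensation at pyrone C3 forms the transient 3-arylidenepyran-2,4-dione F4.
  - F4 is reduced by hydride transfer before a second pyrone or the acetyl enol can add, which gives 18.

Step 1.
- **What may go wrong:** bromine may enter at C6 instead of C2, a second bromination may follow, or bromine may oxidise the catechol.
- **Fallback:** it sets out from 1 and comes back at 3.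
  - The most acidic 4-OH (para to the formyl group) is benzylated selectively (BnBr 1.0 equiv, NaHCO3, NaI cat., DMF, 40 °C). This gives 4-(benzyloxy)-3-hydroxy-5-methoxybenzaldehyde F5.
  - The remaining monophenol is brominated with NBS and catalytic diisopropylamine in CH2Cl2. Under these conditions an N-bromoamine hydrogen-bonded to the phenol delivers bromine to the ortho position, and C2 is the only free ortho site. The product is 4-(benzyloxy)-2-bromo-3-hydroxy-5-methoxybenzaldehyde F6.
  - Benzylation of F6 (BnBr, K2CO3, DMF) gives 3.

Step 13.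
- **What may go wrong:** the secondary alkyl benzyl ether may cleave slowly, so that reduction of the pyrone C5=C6 bond or of the aryl ketone sets in before debenzylation is complete.
- **Fallback:** it sets out from 18 and comes back at 19, and it replaces reduction by Lewis acid cleavage. BCl3 with pentamethylbenzene as benzyl cation scavenger (CH2Cl2, −78 °C, MeOH quench) should remove all three benzyl groups. At this temperature the 5-OMe group, which is not chelation-activated, should stay. No new compound is made.

Further compounds
F1 | step 12 | 6-[(2S)-2-(benzyloxy)propyl]-4-hydroxy-2H-pyran-2-one | O=c1cc(O)cc(C[C@H](C)OCc2ccccc2)o1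
F2 | step 12 | 3,4-bis(benzyloxy)-2-(1-ethoxyethenyl)-5-methoxybenzaldehyde | COc1cc(C=O)c(C(=C)OCC)c(OCc2ccccc2)c1OCc1ccccc1
F3 | step 12 | 2-acetyl-3,4-bis(benzyloxy)-5-methoxybenzaldehyde | COc1cc(C=O)c(C(C)=O)c(OCc2ccccc2)c1OCc1ccccc1
F4 | step 12 | 3-{[2-acetyl-3,4-bis(benzyloxy)-5-methoxyphenyl]methylidene}-6-[(2S)-2-(benzyloxy)propyl]-2H-pyran-2,4(3H)-dione | COc1cc(C=C2C(=O)C=C(C[C@H](C)OCc3ccccc3)OC2=O)c(C(C)=O)c(OCc2ccccc2)c1OCc1ccccc1
F5 | step 1 | 4-(benzyloxy)-3-hydroxy-5-methoxybenzaldehyde | COc1cc(C=O)cc(O)c1OCc1ccccc1
F6 | step 1 | 4-(benzyloxy)-2-bromo-3-hydroxy-5-methoxybenzaldehyde | COc1cc(C=O)c(Br)c(O)c1OCc1ccccc1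
F0 | step 13 | none | none
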